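The data are simulated with constants of no real substance; scatter was added.

I compared two times in the flask, the feed of G and the time on which Z falls, and I reckoned with their ratio.

in all of them: Q 0.25 mM
- gamma: Z 0.25 M; G 0.15 M (fed, over 50 s); run made earlier
- zeta: Z 0.25 M; G 0.22 M (fed, over 50 s); run made earlier
- theta: Z 0.38 M; G 0.30 M (fed, over 50 s); run made earlier
- flask: Z 0.25 M; G 0.300 M (fed, over 50 s); time 4.0 min

| run | time / min | L / % |
|---|---|---|
| gamma | 0.333 | 1.7 |
| gamma | 0.500 | 1.8 |
| gamma | 0.667 | 4.2 |
| gamma | 1.00 | 7.6 |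
| gamma | 1.50 | 9.9 |
| gamma | 2.50 | 17.8 |
| gamma | 4.00 | 26.9 |
| zeta | 0.200 | 0.3 |
| zeta | 0.667 | 4.0 |
| zeta | 1.00 | 8.3 |
| zeta | 1.50 | 15.2 |
| zeta | 2.50 | 22.7 |
| zeta | 3.00 | 29.9 |
| zeta | 4.00 | 36.2 |
| theta | 0.833 | 3.3 |
| theta | 1.50 | 12.7 |
| theta | 2.50 | 20.1 |
| theta | 3.00 | 25.9 |
| theta | 4.00 | 34.8 |

(standard deviation of a reading: 1 percentage point)

- amount of L in percent of the Z charged, at 12 s, 1.0 min and 4.0 min

The second time, which I called the clock, was the time in which Z falls by a factor e, pseudo-first-order, with the flask's whole G charge standing against it. I took the rate as proportional to Z and to G, and I took L as using one G for each Z. A steady feed then acts, once it has ended, like a batch begun at half the dosing time. The last zeta reading, from a run with the flask's Z and a scatter of 1 percentage point, with G taken as its charge less half of what that L used, gave a clock of 4.64 min. The flask's feed was shorter than the clock, at a ratio of 0.179, so I solved each end separately and joined them at the delayed start. During the feed G grows with time and L with the square of time, which gave me 0.517% at 12 s. After it, Z decays on the clock, which gave me 11.8% at 1.0 min. With mean G lowered for a conversion near half, I got 45.7% at 4.0 min.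

The forecast, noting that “the Z effect looks weaker at high concentration, possibly some saturation”, gave 0.5%, 11% and 44%.

The flask gave 0.647%, 9.95% and 45.2%.

    G + X ⇌ E (K = 6.30 M⁻¹, k = 75.0 M⁻¹ s⁻¹)
    J → Q + L (k = 82.0 s⁻¹)
    E → J (k = 6.80 s⁻¹)
    Z + Q ⇌ X (K = 7.90 M⁻¹, k = 76.0 M⁻¹ s⁻¹)

At 1.95 min in the flask, the forward step from Z and Q to X had a half-life of 0.047 s for Q but 1.7 min for Z. At 4.00 min the catalyst stood as Q 43.8%, X 31.0%, E 23.2% and J 1.93%. The flask's own final L gives a clock of 4.84 min, beside 4.64 min from zeta. A second flask with twice the G reached 61.0% L, which gives a clock of 3.32 min, longer than the halved clock of 2.32 min.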